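**Plan** (germacrane numbering: ring C1–C10, lactone carbons C11–C13, C14 on C10, C15 on C4)
- Retrosynthesis cuts, in order: the C8 ester C–O bond; the lactone bond O6–C12, exchanged for O8–C12 (translactonization); the ring bond C6–C7; the butenolide C7=C11 (metathesis) and O8–C12 (acylation); then C9–C10 and C1=C10.
- Forward: geraniol gives C1–C6 and C15; an α-iodo Wittig reaction adds C10/C14 as a Z-vinyl iodide; (R)-epichlorohydrin adds C7–C9; acylation and ring-closing metathesis build a butenolide (C11–C13); epoxidation and oxidation give the epoxy aldehyde; then the ten-membered ring closes, the lactone moves from O8 to O6, and the C8 ester is attached.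
- Enabling feature: C7 lies between two oxygenated carbons (C6, C8) and is the γ-carbon of the allyl unit C13–C11=C7, whose central carbon carries C12. Parking C12 on O8 as a five-membered butenolide ring (O8, C8, C7, C11, C12) turns C13–Br into an allyl donor with locked olefin geometry and locked C7–C8 rotamer; C6, as an aldehyde, is the acceptor.
- Stereochemistry: C8 is bought ((R)-epichlorohydrin); C4/C5 come from a catalytic Sharpless epoxidation; C6 and C7 are both set in the ring closure, relayed from C8 through the flat butenolide and a chair transition state. Z-C1=C10 comes from the iodo ylide, E-C4=C5 from geraniol, the side-chain E-olefin from a stabilized ylide.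

Key step: step 12

**Route**

Step 1
Reactants: 1 geraniol
Product: 2 geranyl tert-butyldimethylsilyl ether
Conditions: TBSCl, imidazole, DMF, 0 °C → rt
Reagents that add atoms: tert-butyldimethylsilyl chloride, C[Si](C)(Cl)C(C)(C)C
Why: Standard silylation of a primary allylic alcohol; the TBS ether should tolerate the ylide and organolithium steps that follow.

Step 2
Reactants: 2 geranyl tert-butyldimethylsilyl ether
Product: 3 6,7-epoxygeranyl tert-butyldimethylsilyl ether (racemic at the oxirane CH)
Conditions: mCPBA (1.05 equiv), NaHCO3, CH2Cl2, −20 → 0 °C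
Reagents that add atoms: meta-chloroperoxybenzoic acid, OOC(=O)c1cccc(Cl)c1
Why: Prilezhaev epoxidation should favour the remote trisubstituted olefin, because the 2,3-olefin is deactivated by the allylic silyloxy group; the new stereocentre is uncontrolled and is destroyed in step 3.

Step 3
Reactants: 3 6,7-epoxygeranyl tert-butyldimethylsilyl ether
Product: 5 (4E)-6-[(tert-butyldimethylsilyl)oxy]-4-methylhex-4-enal, via diol 4 (not isolated)
Conditions: H5IO6 (1.1 equiv), THF/H2O, 0 °C, short reaction time
Reagents that add atoms: none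
Why: Epoxide hydrolysis followed by Malaprade glycol cleavage removes the isopropylidene terminus as acetone and leaves the C1 aldehyde with the E-C4=C5 olefin untouched.

Step 4
Reactants: 5 (4E)-6-[(tert-butyldimethylsilyl)oxy]-4-methylhex-4-enal; 6 ethyltriphenylphosphonium iodide
Product: 10 tert-butyl{[(2E,6Z)-7-iodo-3-methylocta-2,6-dien-1-yl]oxy}dimethylsilane, via ethylidene ylide 7 (not isolated), via iodophosphonium iodide 8 (not isolated), via iodo ylide 9 (not isolated)
Conditions: 6, n-BuLi, THF, 0 °C; I2, −78 °C; NaHMDS, −20 °C; then 5, −78 °C → rt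
Reagents that add atoms: iodine, II
Why: Wittig olefination with the α-iodo ylide (Stork–Zhao type) is kinetically controlled and should place iodine cis to the alkyl chain, which fixes the later Z-C1=C10 geometry.

Step 5
Reactants: 10 tert-butyl{[(2E,6Z)-7-iodo-3-methylocta-2,6-dien-1-yl]oxy}dimethylsilane; 11 (R)-epichlorohydrin
Product: 13 (2R,4Z,8E)-10-[(tert-butyldimethylsilyl)oxy]-1-chloro-4,8-dimethyldeca-4,8-dien-2-ol, via vinyllithium 12 (not isolated)
Conditions: t-BuLi (2.0 equiv), Et2O, −78 °C; then 11, BF3·OEt2, −78 °C; H2O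
Reagents that add atoms: none
Why: Iodine–lithium exchange proceeds with retention of olefin geometry, and the BF3-assisted SN2 opening occurs at the unsubstituted oxirane carbon, so the C8 stereocentre of 11 is carried over untouched and the C–Cl bond survives at −78 °C.

Step 6
Reactants: 13 (2R,4Z,8E)-10-[(tert-butyldimethylsilyl)oxy]-1-chloro-4,8-dimethyldeca-4,8-dien-2-ol
Product: 15 (3R,5Z,9E)-11-[(tert-butyldimethylsilyl)oxy]-5,9-dimethylundeca-1,5,9-trien-3-ol, via terminal epoxide 14 (not isolated)
Conditions: Me3S+ I− (4 equiv), n-BuLi (3.8 equiv), THF, −10 °C → rt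
Reagents that add atoms: trimethylsulfonium iodide, C[S+](C)C.[I-]
Why: Excess dimethylsulfonium methylide first closes the chlorohydrin to the epoxide, then opens it at CH2 and eliminates dimethyl sulfide (one-carbon epoxide-to-allylic-alcohol homologation); the C8–O bond is never broken, so the configuration is retained.

Step 7
Reactants: 15 (3R,5Z,9E)-11-[(tert-butyldimethylsilyl)oxy]-5,9-dimethylundeca-1,5,9-trien-3-ol; 16 2-(bromomethyl)acrylic acid
Product: 17 (3R,5Z,9E)-11-[(tert-butyldimethylsilyl)oxy]-5,9-dimethylundeca-1,5,9-trien-3-yl 2-(bromomethyl)prop-2-enoate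
Conditions: DCC, DMAP (2 mol %), CH2Cl2, −10 °C → rt
Reagents that add atoms: none
Why: Carbodiimide (Steglich-type) esterification with minimal nucleophilic catalyst at low temperature should acylate O8 without displacing the allylic bromide; no stereocentre is affected.

Step 8
Reactants: 17 (3R,5Z,9E)-11-[(tert-butyldimethylsilyl)oxy]-5,9-dimethylundeca-1,5,9-trien-3-yl 2-(bromomethyl)prop-2-enoate
Product: 18 (5R)-3-(bromomethyl)-5-{(2Z,6E)-8-[(tert-butyldimethylsilyl)oxy]-2,6-dimethylocta-2,6-dien-1-yl}furan-2(5H)-one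
Conditions: Grubbs II (5 mol %), CH2Cl2 (0.01 M), 40 °C
Reagents that add atoms: none
Why: Ring-closing metathesis between the terminal vinyl group and the 1,1-disubstituted acrylate gives the α-substituted butenolide with loss of ethylene; the trisubstituted olefins should be inert, and the ring locks C8 cis to C12.

Step 9
Reactants: 18 (5R)-3-(bromomethyl)-5-{(2Z,6E)-8-[(tert-butyldimethylsilyl)oxy]-2,6-dimethylocta-2,6-dien-1-yl}furan-2(5H)-one
Product: 19 (5R)-3-(bromomethyl)-5-[(2Z,6E)-8-hydroxy-2,6-dimethylocta-2,6-dien-1-yl]furan-2(5H)-one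
Conditions: CSA (10 mol %), MeOH/CH2Cl2 1:1, 0 °C
Reagents that add atoms: none
Why: Acid-catalysed methanolysis of a primary allylic TBS ether avoids fluoride and amine bases, which would attack the allylic bromide.

Step 10
Reactants: 19 (5R)-3-(bromomethyl)-5-[(2Z,6E)-8-hydroxy-2,6-dimethylocta-2,6-dien-1-yl]furan-2(5H)-one
Product: 20 (5R)-3-(bromomethyl)-5-{(2Z)-5-[(2R,3R)-3-(hydroxymethyl)-2-methyloxiran-2-yl]-2-methylpent-2-en-1-yl}furan-2(5H)-one
Conditions: Ti(OiPr)4 (10 mol %), D-(−)-diethyl tartrate (12 mol %), TBHP (2 equiv), 4 Å MS, CH2Cl2, −20 °C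
Reagents that add atoms: tert-butyl hydroperoxide, CC(C)(C)OO
Why: Sharpless asymmetric epoxidation of a geraniol-type E-allylic alcohol; D-(−)-DET should deliver oxygen to the face giving the (2R,3R)-epoxy alcohol (C4 R, C5 R) under reagent control, and the isolated Z-olefin and the electron-poor butenolide are not substrates.

Step 11
Reactants: 20 (5R)-3-(bromomethyl)-5-{(2Z)-5-[(2R,3R)-3-(hydroxymethyl)-2-methyloxiran-2-yl]-2-methylpent-2-en-1-yl}furan-2(5H)-one
Product: 21 (2S,3R)-3-{(3Z)-5-[(2R)-4-(bromomethyl)-5-oxo-2,5-dihydrofuran-2-yl]-4-methylpent-3-en-1-yl}-3-methyloxirane-2-carbaldehyde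
Conditions: Dess–Martin periodinane, NaHCO3, CH2Cl2, 0 °C → rt
Reagents that add atoms: none
Why: Buffered Dess–Martin oxidation gives the α,β-epoxy aldehyde without base or phosphine, so the epoxide centre and the allylic bromide should survive (the change of descriptor at C5 is only a priority change).

Step 12
Reactants: 21 (2S,3R)-3-{(3Z)-5-[(2R)-4-(bromomethyl)-5-oxo-2,5-dihydrofuran-2-yl]-4-methylpent-3-en-1-yl}-3-methyloxirane-2-carbaldehyde
Product: 23 (4R,5R,6S,7S,8R)-4,5-epoxy-6-hydroxygermacra-1(10)Z,11(13)-dien-12,8-olide (cis-fused α-methylene lactone on C7–C8), via allylchromium 22 (not isolated)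
Conditions: CrCl2 (8 equiv), THF, rt, syringe-pump addition of 21 (final 2 mM); H2O
Reagents that add atoms: none
Why: CrCl2 inserts into the allylic C13–Br bond to give allylchromium(III) 22, which adds through its γ-carbon C7 to the C6 aldehyde in a closed six-membered chair (Cr, O, C6, C7, C11, C13); this is an intramolecular Nozaki–Hiyama–Kishi (Barbier-type) allylation, the reaction type used to close germacranolide ten-membered rings at this bond from 2-(bromomethyl)acrylate-type halides, here with an α-(bromomethyl)butenolide as the allyl donor. The ten-membered carbocycle closes in a 10-exo-trig mode at the carbonyl carbon with SE2′ transposition of the allyl unit, so C11=C13 emerges as the exocyclic methylene; no other ring forms in this step. C7: the butenolide is flat and carries the tether (C9) on C8, so the aldehyde should be delivered to the face of C7 syn to C9 (cis-fused lactone), which relays the bought C8 centre. C6: the ring O8–C12 holds C8 trans to the CH2Cr terminus (E-type allyl that cannot isomerize), so the chair with C5 equatorial should give the anti relationship that corresponds to a 6,7-trans lactone. The step needs γ- over α-attack, ring closure over dimerization or protonation, and addition to the aldehyde face that gives 6S; these are secured by the chair, by slow addition at high dilution, and by the turn elements (Z-C1=C10 and the trans-epoxide) that hold C6 over C7, while epoxide and lactone are expected to be inert to Cr(II)/Cr(III).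

Step 13
Reactants: 23 (4R,5R,6S,7S,8R)-4,5-epoxy-6-hydroxygermacra-1(10)Z,11(13)-dien-12,8-olide
Product: 24 (4R,5R,6S,7R,8R)-4,5-epoxy-8-hydroxygermacra-1(10)Z,11(13)-dien-12,6-olide (trans-fused α-methylene lactone on C6–C7)
Conditions: DBU (0.2 equiv), CH2Cl2, 0 °C → rt
Reagents that add atoms: none
Why: Base-catalysed translactonization (O6 adds to C12 in a 5-exo-trig sense, O8 leaves) should favour the trans-β,γ-disubstituted lactone over the cis-fused one and frees the C8 hydroxyl; no stereocentre is touched, since C7 is not α to the carbonyl.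

Step 14
Reactants: 25 (tert-butyldimethylsilyloxy)acetaldehyde; 26 ethyl 2-(triphenylphosphoranylidene)propanoate
Product: 27 ethyl (2E)-4-[(tert-butyldimethylsilyl)oxy]-2-methylbut-2-enoate
Conditions: CH2Cl2, rt → 40 °C
Reagents that add atoms: none
Why: Wittig olefination with a stabilized α-methyl ylide should give the E (tiglate-type) trisubstituted enoate.

Step 15
Reactants: 27 ethyl (2E)-4-[(tert-butyldimethylsilyl)oxy]-2-methylbut-2-enoate
Product: 28 (2E)-4-[(tert-butyldimethylsilyl)oxy]-2-methylbut-2-enoic acid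
Conditions: LiOH·H2O, THF/MeOH/H2O, 0 °C → rt; then 1 M HCl to pH 4 at 0 °C
Reagents that add atoms: lithium hydroxide, [Li+].[OH-]
Why: Saponification by acyl–oxygen cleavage; the primary TBS ether should survive hydroxide and a brief, cold acidification to pH 4.

Step 16
Reactants: 24 (4R,5R,6S,7R,8R)-4,5-epoxy-8-hydroxygermacra-1(10)Z,11(13)-dien-12,6-olide; 28 (2E)-4-[(tert-butyldimethylsilyl)oxy]-2-methylbut-2-enoic acid
Product: 30 (4R,5R,6S,7R,8R)-4,5-epoxy-8-{[(2E)-4-(tert-butyldimethylsilyloxy)-2-methylbut-2-enoyl]oxy}germacra-1(10)Z,11(13)-dien-12,6-olide, via mixed anhydride 29 (not isolated)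
Conditions: 28, 2,4,6-trichlorobenzoyl chloride, Et3N, THF, rt; then 24, DMAP, toluene, rt
Reagents that add atoms: none
Why: Yamaguchi esterification acylates hindered secondary alcohols through the acylpyridinium derived from the less hindered carbonyl of the mixed anhydride; the C8–O bond is not broken and the enoate geometry is retained.

Step 17
Reactants: 30 (4R,5R,6S,7R,8R)-4,5-epoxy-8-{[(2E)-4-(tert-butyldimethylsilyloxy)-2-methylbut-2-enoyl]oxy}germacra-1(10)Z,11(13)-dien-12,6-olide
Product: 31 CNP0198076.5, (4R,5R,6S,7R,8R)-4,5-epoxy-8-{[(2E)-4-hydroxy-2-methylbut-2-enoyl]oxy}germacra-1(10)Z,11(13)-dien-12,6-olide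
Conditions: HF·pyridine, pyridine, THF, 0 °C
Reagents that add atoms: none
Why: Buffered HF·pyridine cleaves the primary allylic TBS ether under conditions that the epoxide, the α-methylene lactone and the enoate ester are expected to tolerate.

**Compound list**

1 | geraniol | CC(C)=CCC/C(C)=C/CO | starting material
2 | geranyl tert-butyldimethylsilyl ether | CC(C)=CCC/C(C)=C/CO[Si](C)(C)C(C)(C)C | intermediate
3 | 6,7-epoxygeranyl tert-butyldimethylsilyl ether (racemic at the oxirane CH) | CC1(C)OC1CC/C(C)=C/CO[Si](C)(C)C(C)(C)C | intermediate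
4 | (6E)-8-[(tert-butyldimethylsilyl)oxy]-2,6-dimethyloct-6-ene-2,3-diol (racemic) | CC(C)(O)C(O)CC/C(C)=C/CO[Si](C)(C)C(C)(C)C | intermediate (not isolated)
5 | (4E)-6-[(tert-butyldimethylsilyl)oxy]-4-methylhex-4-enal | O=CCC/C(C)=C/CO[Si](C)(C)C(C)(C)C | intermediate
6 | ethyltriphenylphosphonium iodide | CC[P+](c1ccccc1)(c1ccccc1)c1ccccc1.[I-] | starting material
7 | ethylidenetriphenylphosphorane | CC=P(c1ccccc1)(c1ccccc1)c1ccccc1 | intermediate (not isolated)
8 | (1-iodoethyl)triphenylphosphonium iodide | CC(I)[P+](c1ccccc1)(c1ccccc1)c1ccccc1.[I-] | intermediate (not isolated)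
9 | (1-iodoethylidene)triphenylphosphorane | CC(I)=P(c1ccccc1)(c1ccccc1)c1ccccc1 | intermediate (not isolated)
10 | tert-butyl{[(2E,6Z)-7-iodo-3-methylocta-2,6-dien-1-yl]oxy}dimethylsilane | C/C(I)=C/CC/C(C)=C/CO[Si](C)(C)C(C)(C)C | intermediate
11 | (R)-epichlorohydrin | ClC[C@H]1CO1 | starting material
12 | (2E,6E)-8-[(tert-butyldimethylsilyl)oxy]-6-methylocta-2,6-dien-2-yllithium | C/C([Li])=C/CC/C(C)=C/CO[Si](C)(C)C(C)(C)C | intermediate (not isolated)
13 | (2R,4Z,8E)-10-[(tert-butyldimethylsilyl)oxy]-1-chloro-4,8-dimethyldeca-4,8-dien-2-ol | ClC[C@H](O)C/C(C)=C\CC/C(C)=C/CO[Si](C)(C)C(C)(C)C | intermediate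
14 | (2R)-2-{(2Z,6E)-8-[(tert-butyldimethylsilyl)oxy]-2,6-dimethylocta-2,6-dien-1-yl}oxirane | C1O[C@@H]1C/C(C)=C\CC/C(C)=C/CO[Si](C)(C)C(C)(C)C | intermediate (not isolated)
15 | (3R,5Z,9E)-11-[(tert-butyldimethylsilyl)oxy]-5,9-dimethylundeca-1,5,9-trien-3-ol | C=C[C@H](O)C/C(C)=C\CC/C(C)=C/CO[Si](C)(C)C(C)(C)C | intermediate
16 | 2-(bromomethyl)acrylic acid | C=C(CBr)C(=O)O | starting material
17 | (3R,5Z,9E)-11-[(tert-butyldimethylsilyl)oxy]-5,9-dimethylundeca-1,5,9-trien-3-yl 2-(bromomethyl)prop-2-enoate | C=C[C@H](OC(=O)C(=C)CBr)C/C(C)=C\CC/C(C)=C/CO[Si](C)(C)C(C)(C)C | intermediate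
18 | (5R)-3-(bromomethyl)-5-{(2Z,6E)-8-[(tert-butyldimethylsilyl)oxy]-2,6-dimethylocta-2,6-dien-1-yl}furan-2(5H)-one | O=C1O[C@H](C/C(C)=C\CC/C(C)=C/CO[Si](C)(C)C(C)(C)C)C=C1CBr | intermediate
19 | (5R)-3-(bromomethyl)-5-[(2Z,6E)-8-hydroxy-2,6-dimethylocta-2,6-dien-1-yl]furan-2(5H)-one | O=C1O[C@H](C/C(C)=C\CC/C(C)=C/CO)C=C1CBr | intermediate
20 | (5R)-3-(bromomethyl)-5-{(2Z)-5-[(2R,3R)-3-(hydroxymethyl)-2-methyloxiran-2-yl]-2-methylpent-2-en-1-yl}furan-2(5H)-one | O=C1O[C@H](C/C(C)=C\CC[C@@]2(C)O[C@@H]2CO)C=C1CBr | intermediate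
21 | (2S,3R)-3-{(3Z)-5-[(2R)-4-(bromomethyl)-5-oxo-2,5-dihydrofuran-2-yl]-4-methylpent-3-en-1-yl}-3-methyloxirane-2-carbaldehyde | O=C1O[C@H](C/C(C)=C\CC[C@@]2(C)O[C@@H]2C=O)C=C1CBr | intermediate
22 | allylchromium(III) dichloride derived from 21 (Cr on C13) | O=C1O[C@H](C/C(C)=C\CC[C@@]2(C)O[C@@H]2C=O)C=C1C[Cr](Cl)Cl | intermediate (not isolated)
23 | (4R,5R,6S,7S,8R)-4,5-epoxy-6-hydroxygermacra-1(10)Z,11(13)-dien-12,8-olide | C=C1C(=O)O[C@@H]2C/C(C)=C\CC[C@@]3(C)O[C@@H]3[C@@H](O)[C@H]12 | intermediate
24 | (4R,5R,6S,7R,8R)-4,5-epoxy-8-hydroxygermacra-1(10)Z,11(13)-dien-12,6-olide | C=C1C(=O)O[C@H]2[C@H]1[C@H](O)C/C(C)=C\CC[C@@]1(C)O[C@H]21 | intermediate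
25 | (tert-butyldimethylsilyloxy)acetaldehyde | O=CCO[Si](C)(C)C(C)(C)C | starting material
26 | ethyl 2-(triphenylphosphoranylidene)propanoate | CCOC(=O)C(C)=P(c1ccccc1)(c1ccccc1)c1ccccc1 | starting material
27 | ethyl (2E)-4-[(tert-butyldimethylsilyl)oxy]-2-methylbut-2-enoate | CCOC(=O)/C(C)=C/CO[Si](C)(C)C(C)(C)C | intermediate
28 | (2E)-4-[(tert-butyldimethylsilyl)oxy]-2-methylbut-2-enoic acid | OC(=O)/C(C)=C/CO[Si](C)(C)C(C)(C)C | intermediate
29 | mixed anhydride of 28 with 2,4,6-trichlorobenzoic acid | O=C(OC(=O)/C(C)=C/CO[Si](C)(C)C(C)(C)C)c1c(Cl)cc(Cl)cc1Cl | intermediate (not isolated)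
30 | (4R,5R,6S,7R,8R)-4,5-epoxy-8-{[(2E)-4-(tert-butyldimethylsilyloxy)-2-methylbut-2-enoyl]oxy}germacra-1(10)Z,11(13)-dien-12,6-olide | C=C1C(=O)O[C@H]2[C@H]1[C@H](OC(=O)/C(C)=C/CO[Si](C)(C)C(C)(C)C)C/C(C)=C\CC[C@@]1(C)O[C@H]21 | intermediate
31 | CNP0198076.5, (4R,5R,6S,7R,8R)-4,5-epoxy-8-{[(2E)-4-hydroxy-2-methylbut-2-enoyl]oxy}germacra-1(10)Z,11(13)-dien-12,6-olide | C=C1C(=O)O[C@H]2[C@H]1[C@H](OC(=O)/C(C)=C/CO)C/C(C)=C\CC[C@@]1(C)O[C@H]21 | target

**Step count**

Total: 17 steps (15 in the main line, 2 for the side-chain acid). Longest linear sequence: 15 steps (steps 1–13, 16, 17).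

**Steps most likely to fail**

Step 12. The ring closure may suffer from poor facial selectivity at the aldehyde: the required addition puts O6 syn to the epoxide oxygen, which is opposite to the Felkin–Anh preference of an α,β-epoxy aldehyde, so the chair and the tether have to override an intrinsic bias. Intermolecular coupling or protonation of the allylchromium may also compete with medium-ring closure. The fallback postpones the epoxide so that the aldehyde carries no α-stereocentre. It sets out from alcohol 19, which is oxidized with MnO2 in CH2Cl2 to the enal (5R)-3-(bromomethyl)-5-[(2Z,6E)-2,6-dimethyl-8-oxoocta-2,6-dien-1-yl]furan-2(5H)-one F1. The same CrCl2 ring closure under high dilution, now a 1,2-addition to an enal governed only by the chair and the butenolide face, should give the 4,5-olefin analogue of 23 (4E; same configuration at C6, C7 and C8) F2. A hydroxyl-directed epoxidation of the cyclic allylic alcohol (Ti(OiPr)4, TBHP, CH2Cl2, −20 °C) should then give the threo epoxy alcohol, because the C15 methyl group cis to the carbinol carbon enforces the A(1,3)-minimized conformer. This returns to the route at compound 23.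

Step 13. The acyl shift may stop at an unfavourable equilibrium between the cis-fused C8 lactone and the trans-fused C6 lactone, or the base may move the exocyclic olefin into the ring. The fallback frees O8 by reduction and rebuilds the lactone at O6 by oxidation, so no equilibrium is involved. It sets out from 23, which is silylated (TESOTf, 2,6-lutidine, −78 °C) to the 6-O-triethylsilyl ether of 23 F3. DIBAL-H (CH2Cl2, −78 → 0 °C) reduces the lactone to the C12/C8 diol F4. The primary allylic hydroxyl is silylated selectively (TESCl, imidazole, −20 °C) to the 12-O-triethylsilyl ether F5. Yamaguchi esterification of the C8 hydroxyl with acid 28 gives the C8 ester F6. PPTS in MeOH at 0 °C removes both triethylsilyl groups, leaving the TBS ether, to give the C6/C12 diol F7. TEMPO/PhI(OAc)2 oxidizes the primary allylic alcohol, and the lactol formed with O6 is oxidized on to the lactone. This returns to the route at compound 30.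

Step 16. Under Et3N/DMAP the lactone may migrate back from O6 to O8 before the hindered C8 hydroxyl is acylated, which would give acylation at O6; the acylation itself may also be slow. The fallback acylates without base and builds the enoate afterwards. It sets out from 24, which is esterified with 2-(diethoxyphosphoryl)propanoic acid and DCC in CH2Cl2 (base-free, through the phosphonoketene) to the C8 2-(diethoxyphosphoryl)propanoate of 24 (epimers at the phosphonate carbon) F8. A Horner–Wadsworth–Emmons reaction with aldehyde 25 (LiCl, i-Pr2NEt, MeCN) should give the E-trisubstituted enoate. This returns to the route at compound 30.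

Further compounds
F1 | step 12 | (5R)-3-(bromomethyl)-5-[(2Z,6E)-2,6-dimethyl-8-oxoocta-2,6-dien-1-yl]furan-2(5H)-one | O=C1O[C@H](C/C(C)=C\CC/C(C)=C/C=O)C=C1CBr
F2 | step 12 | 4,5-olefin analogue of 23: 6-hydroxygermacra-1(10)Z,4E,11(13)-trien-12,8-olide with the C6, C7, C8 configuration of 23 | C=C1C(=O)O[C@@H]2C/C(C)=C\CC/C(C)=C/[C@@H](O)[C@H]12
F3 | step 13 | 6-O-triethylsilyl ether of 23 | C=C1C(=O)O[C@@H]2C/C(C)=C\CC[C@@]3(C)O[C@@H]3[C@@H](O[Si](CC)(CC)CC)[C@H]12
F4 | step 13 | 4,5-epoxy-6-(triethylsilyloxy)germacra-1(10)Z,11(13)-diene-8,12-diol (configuration of 23) | C=C(CO)[C@@H]1[C@H](O)C/C(C)=C\CC[C@@]2(C)O[C@@H]2[C@H]1O[Si](CC)(CC)CC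
F5 | step 13 | 12-O-triethylsilyl ether of F4 | C=C(CO[Si](CC)(CC)CC)[C@@H]1[C@H](O)C/C(C)=C\CC[C@@]2(C)O[C@@H]2[C@H]1O[Si](CC)(CC)CC
F6 | step 13 | 8-O-[(2E)-4-(tert-butyldimethylsilyloxy)-2-methylbut-2-enoyl] ester of F5 | C=C(CO[Si](CC)(CC)CC)[C@@H]1[C@H](OC(=O)/C(C)=C/CO[Si](C)(C)C(C)(C)C)C/C(C)=C\CC[C@@]2(C)O[C@@H]2[C@H]1O[Si](CC)(CC)CC
F7 | step 13 | 6,12-diol obtained from F6 by removal of both triethylsilyl groups | C=C(CO)[C@@H]1[C@H](OC(=O)/C(C)=C/CO[Si](C)(C)C(C)(C)C)C/C(C)=C\CC[C@@]2(C)O[C@@H]2[C@H]1O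
F8 | step 16 | 8-O-[2-(diethoxyphosphoryl)propanoyl] ester of 24 | C=C1C(=O)O[C@H]2[C@H]1[C@H](OC(=O)C(C)P(=O)(OCC)OCC)C/C(C)=C\CC[C@@]1(C)O[C@H]21
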